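Numbering: target naphthalen-1-one skeleton, used for all intermediates (C-1 ketone, C-2, C-3 sec-butyl, C-4 quaternary, C-4a, C-5 to C-8, C-8a); ring A = C-1, C-2, C-3, C-4, C-4a, C-8a; ring B = C-4a, C-5, C-6, C-7, C-8, C-8a.
Retrosynthesis: cut the vinylogous ester (C–OMe bond, then the ynone C–C bond back to a C-4 aldehyde), the C-7 methyl (from a C-7 ketone), ring B at C-4a–C-5 and C-8–C-8a, and ring A at C-3–C-4 and C-4a–C-8a.
Enabling feature: ring B hangs on the tertiary carbinol C-8a next to the C-1 ketone, so C-1/C-8a is a masked ring-A α-diketone. Its enol makes C-4a a donor and its keto form makes C-8a an acceptor; with the C-7 oxygen 1,5 to C-8a, ring B is a Michael–aldol (Robinson) retron for (E)-pent-3-en-2-one.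
Forward order: ring A by catalytic asymmetric Diels–Alder reaction of a 2-silyloxydiene with methacrolein, Rubottom and SeO2 oxidations to the ring-A diosphenol, ring B last by amine-catalysed Michael–aldol annulation, methyl addition at C-7, then the (E)-β-methoxy enone.
Stereochemistry: sec-butyl centre from (S)-2-methylbutan-1-ol; C-3/C-4 from the endo cycloaddition under oxazaborolidinium control; C-2 from epoxidation anti to the sec-butyl group; C-5 from the amine catalyst; C-4a/C-8a from the chair–chair trans-decalin aldol; C-7 from equatorial attack.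

Key step: step 8

Remark: (S)-2-methylbutan-1-ol, 3-(triphenylphosphoranylidene)butan-2-one, methacrolein and (E)-pent-3-en-2-one are taken as commercial; the carbinol centre created in step 12 is carried as both epimers because step 13 removes it.

Step 1
Reactants: 1 (S)-2-methylbutan-1-ol; 2 3-(triphenylphosphoranylidene)butan-2-one
Product: 4 (3E,5S)-3,5-dimethylhept-3-en-2-one, via (S)-2-methylbutanal 3 (not isolated)
Conditions: TEMPO (10 mol %), PhI(OAc)2, CH2Cl2, rt; then 2, 40 °C
Reagents that add atoms: none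
Why: Oxoammonium oxidation to the volatile, epimerisable aldehyde followed in the same flask by a Wittig olefination with the stabilised ylide should give the (E)-trisubstituted enone, the (S) centre of the chiral-pool alcohol being carried through unchanged.

Step 2
Reactants: 4 (3E,5S)-3,5-dimethylhept-3-en-2-one
Product: 5 tert-butyl{[(3E,5S)-3,5-dimethylhepta-1,3-dien-2-yl]oxy}dimethylsilane
Conditions: TBSOTf, Et3N, CH2Cl2, 0 °C
Reagents that add atoms: tert-butyldimethylsilyl triflate, CC(C)(C)[Si](C)(C)OS(=O)(=O)C(F)(F)F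
Why: Soft enolisation (silyl triflate/amine) at the only α′-methyl group should give the cross-conjugated 2-silyloxydiene without touching the (E)-alkene or the allylic stereocentre.

Step 3
Reactants: 5 tert-butyl{[(3E,5S)-3,5-dimethylhepta-1,3-dien-2-yl]oxy}dimethylsilane; 6 methacrolein
Product: 7 (1R,2S)-2-[(2S)-butan-2-yl]-4-[(tert-butyldimethylsilyl)oxy]-1,3-dimethylcyclohex-3-ene-1-carbaldehyde
Conditions: (R)-3,3-diphenyl-1-(2-methylphenyl)tetrahydro-1H,3H-pyrrolo[1,2-c][1,3,2]oxazaborole·Tf2NH (20 mol %), CH2Cl2, −78 → −40 °C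
Reagents that add atoms: none
Why: Lewis-acid-catalysed Diels–Alder reaction in which the 2-silyloxy group directs the para regiochemistry (diene CH2 to the enal β-carbon), the formyl group reacts endo so that CHO ends cis to the sec-butyl group (C-3/C-4 relative configuration), and the chiral oxazaborolidinium ion (the (R)-series is assigned by analogy with the usual sense for 2-substituted acroleins) exposes the Si face at C-2 of methacrolein, which sets the absolute configuration of ring A relative to the only weakly biasing sec-butyl centre.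

Step 4
Reactants: 7 the Diels–Alder aldehyde
Product: 8 [(1R,2R)-2-[(2S)-butan-2-yl]-4-[(tert-butyldimethylsilyl)oxy]-1,3-dimethylcyclohex-3-en-1-yl]methanol
Conditions: NaBH4, MeOH/THF, 0 °C
Reagents that add atoms: none
Why: Chemoselective borohydride reduction of the hindered, non-enolisable aldehyde; the silyl enol ether is inert and no stereocentre is affected.

Step 5
Reactants: 8 the primary alcohol
Product: 9 tert-butyl({(4R,5R)-4-[(benzyloxy)methyl]-5-[(2S)-butan-2-yl]-4,6-dimethylcyclohex-1-en-1-yl}oxy)dimethylsilane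
Conditions: NaH, BnBr, Bu4NI (cat.), THF/DMF, 0 °C → rt
Reagents that add atoms: benzyl bromide, BrCc1ccccc1
Why: Williamson etherification of the neopentyl alkoxide; the benzyl ether keeps this oxygen from adding to the later C-8a carbonyl and is removable at the end by hydrogenolysis.

Step 6
Reactants: 9 the benzyl ether silyl enol ether
Product: 11 (2S,3R,4R)-4-[(benzyloxy)methyl]-3-[(2S)-butan-2-yl]-2-hydroxy-2,4-dimethylcyclohexan-1-one, via α-silyloxy ketone 10 (not isolated)
Conditions: mCPBA, CH2Cl2, −20 °C; then HF·pyridine, THF, 0 °C → rt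
Reagents that add atoms: mCPBA, OOC(=O)c1cccc(Cl)c1
Why: Rubottom oxidation in which the peracid should epoxidise the tetrasubstituted silyl enol ether anti to the pseudoaxial sec-butyl group on the neighbouring allylic carbon (C-2 hydroxyl cis to the C-4 methyl), the silyloxy epoxide opens with 1,4-silyl shift to 10, and fluoride frees the tertiary alcohol.

Step 7
Reactants: 11 the α-hydroxy ketone
Product: 12 (4R,5R,6S)-4-[(benzyloxy)methyl]-5-[(2S)-butan-2-yl]-2,6-dihydroxy-4,6-dimethylcyclohex-2-en-1-one
Conditions: SeO2, 1,4-dioxane/H2O, 90 °C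
Reagents that add atoms: selenium dioxide, O=[Se]=O
Why: Riley oxidation: the ketone can enolise only towards C-8a because C-2 is quaternary, so SeO2 should convert that CH2 into the 1,2-diketone, which rests as the diosphenol enolised towards C-4a.

Step 8
Reactants: 12 the ring-A diosphenol; 13 (E)-pent-3-en-2-one
Product: 15 (2S,3R,4S,4aR,5R,8aR)-4-[(benzyloxy)methyl]-3-[(2S)-butan-2-yl]-2,8a-dihydroxy-2,4,5-trimethylhexahydronaphthalene-1,7(2H,8H)-dione, via Michael adduct 14 (not isolated)
Conditions: 13 (3 equiv), 9-amino-9-deoxy-epi-quinine (20 mol %), 2-fluorobenzoic acid (40 mol %), toluene, 40 °C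
Reagents that add atoms: none
Why: The primary amine converts 13 into an iminium ion that is attacked on the Re face of its β-carbon by C-4a of the diosphenol (the enol of the C-1/C-8a α-diketone); the resulting enamine shifts to the methyl terminus, adds to C-8a of the diketo tautomer of 14, and hydrolysis releases the catalyst. The closest known reaction type is the Robinson annulation halted at the ketol stage (amine-catalysed Michael addition followed by a Hajos–Parrish-type enamine aldol), as in Michael/aldol domino reactions of cyclic 1,2-diones with unsaturated carbonyl compounds. Ring B closes in the 6-(enolendo)-exo-trig mode through a chair-like transition state fused to the ring-A chair. C-5 is set by the catalyst (the pseudo-enantiomer exposing the Re face is taken to be the quinine-derived amine); C-4a stays epimerisable through the diosphenol of 14 and should settle with the side chain equatorial and cis to the C-4 methyl; C-8a arises from equatorial attack of C-8 on the C-8a carbonyl, giving the trans-decalin with an axial hydroxyl hydrogen-bonded to the C-2 hydroxyl and the C-5 methyl equatorial. The step needs fused closure at C-8a rather than bridged closure at C-1 or dehydration: C-1 is shielded by the quaternary C-2, the C-5 branch disfavours the internal enamine, the aldol is reversible so the least strained chair–chair ketol should accumulate, and the tertiary ketol should not dehydrate at 40 °C under weakly acidic conditions.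

Step 9
Reactants: 15 the ring-B ketol
Product: 16 (2S,3R,4S,4aR,5R,7R,8aR)-4-[(benzyloxy)methyl]-3-[(2S)-butan-2-yl]-2,7,8a-trihydroxy-2,4,5,7-tetramethyloctahydronaphthalen-1(2H)-one
Conditions: MeLi/CeCl3 (3.5 equiv), THF, −78 °C
Reagents that add atoms: methyllithium, [Li]C (delivered as MeCeCl2, C[Ce](Cl)Cl)
Why: 1,2-Addition of the weakly basic organocerium reagent to the unhindered C-7 ketone; axial approach is blocked by the syn-axial C-8a alkoxide, so equatorial attack should give the axial C-7 hydroxyl cis to the C-8a hydroxyl, while the C-1 ketone, flanked by two fully substituted alkoxide-bearing carbons, should not react and the low basicity limits retro-aldol cleavage.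

Step 10
Reactants: 16 the benzyl ether triol
Product: 17 (2S,3R,4S,4aR,5R,7R,8aR)-3-[(2S)-butan-2-yl]-2,7,8a-trihydroxy-4-(hydroxymethyl)-2,4,5,7-tetramethyloctahydronaphthalen-1(2H)-one
Conditions: H2 (1 atm), Pd/C, EtOAc, rt
Reagents that add atoms: none
Why: Hydrogenolysis of the benzyl ether; no other reducible group is present and the hindered C-1 ketone should not be hydrogenated under these conditions.

Step 11
Reactants: 17 the tetraol
Product: 18 (2S,3R,4S,4aR,5R,7R,8aR)-3-[(2S)-butan-2-yl]-4-formyl-2,7,8a-trihydroxy-2,4,5,7-tetramethyloctahydronaphthalen-1(2H)-one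
Conditions: Dess–Martin periodinane, CH2Cl2, 0 °C → rt
Reagents that add atoms: none
Why: Dess–Martin oxidation of the only non-tertiary alcohol to the non-enolisable neopentyl aldehyde; its trans relationship to the C-8a and C-2 hydroxyls prevents lactol formation.

Step 12
Reactants: 18 the C-4 aldehyde
Product: 19 (2S,3R,4S,4aR,5R,7R,8aR)-3-[(2S)-butan-2-yl]-2,7,8a-trihydroxy-4-(1-hydroxyprop-2-yn-1-yl)-2,4,5,7-tetramethyloctahydronaphthalen-1(2H)-one (both carbinol epimers)
Conditions: HC≡CMgBr (5 equiv), THF, −20 → 0 °C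
Reagents that add atoms: ethynylmagnesium bromide, C#C[Mg]Br
Why: Grignard addition of the small acetylide to the aldehyde after deprotonation of the three tertiary alcohols; the C-1 ketone is shielded, and the new carbinol centre (either epimer) is removed in the next step.

Step 13
Reactants: 19 the propargylic alcohol
Product: 20 (2S,3R,4S,4aR,5R,7R,8aR)-3-[(2S)-butan-2-yl]-2,7,8a-trihydroxy-2,4,5,7-tetramethyl-4-(prop-2-ynoyl)octahydronaphthalen-1(2H)-one
Conditions: Dess–Martin periodinane, CH2Cl2, 0 °C
Reagents that add atoms: none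
Why: Dess–Martin oxidation of the secondary propargylic alcohol to the ynone under non-basic conditions; the tertiary alcohols are inert.

Step 14
Reactants: 20 the ynone
Product: 21 (2S,3R,4S,4aR,5R,7R,8aR)-3-[(2S)-butan-2-yl]-2,7,8a-trihydroxy-4-[(2E)-3-methoxyprop-2-enoyl]-2,4,5,7-tetramethyloctahydronaphthalen-1(2H)-one
Conditions: MeOH, DABCO (10 mol %), 0 °C → rt
Reagents that add atoms: methanol, CO
Why: Amine-catalysed oxa-Michael addition of methanol to the terminal ynone via the ammonium allenolate, which should equilibrate to the thermodynamically preferred (E)-β-methoxy enone; the tertiary alcohols are too hindered to compete with the solvent.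

Compound list
1 | (S)-2-methylbutan-1-ol | CC[C@H](C)CO | starting material
2 | 3-(triphenylphosphoranylidene)butan-2-one | CC(=O)C(C)=P(c1ccccc1)(c1ccccc1)c1ccccc1 | starting material
3 | (S)-2-methylbutanal | CC[C@H](C)C=O | intermediate
4 | (3E,5S)-3,5-dimethylhept-3-en-2-one | CC[C@H](C)/C=C(\C)C(C)=O | intermediate
5 | tert-butyl{[(3E,5S)-3,5-dimethylhepta-1,3-dien-2-yl]oxy}dimethylsilane | CC[C@H](C)/C=C(\C)C(=C)O[Si](C)(C)C(C)(C)C | intermediate
6 | methacrolein (2-methylprop-2-enal) | CC(=C)C=O | starting material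
7 | (1R,2S)-2-[(2S)-butan-2-yl]-4-[(tert-butyldimethylsilyl)oxy]-1,3-dimethylcyclohex-3-ene-1-carbaldehyde | CC[C@H](C)[C@@H]1[C@](C)(C=O)CCC(O[Si](C)(C)C(C)(C)C)=C1C | intermediate
8 | [(1R,2R)-2-[(2S)-butan-2-yl]-4-[(tert-butyldimethylsilyl)oxy]-1,3-dimethylcyclohex-3-en-1-yl]methanol | CC[C@H](C)[C@@H]1[C@](C)(CO)CCC(O[Si](C)(C)C(C)(C)C)=C1C | intermediate
9 | tert-butyl({(4R,5R)-4-[(benzyloxy)methyl]-5-[(2S)-butan-2-yl]-4,6-dimethylcyclohex-1-en-1-yl}oxy)dimethylsilane | CC[C@H](C)[C@@H]1[C@](C)(COCc2ccccc2)CCC(O[Si](C)(C)C(C)(C)C)=C1C | intermediate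
10 | (2S,3R,4R)-4-[(benzyloxy)methyl]-3-[(2S)-butan-2-yl]-2-[(tert-butyldimethylsilyl)oxy]-2,4-dimethylcyclohexan-1-one | CC[C@H](C)[C@@H]1[C@](C)(COCc2ccccc2)CCC(=O)[C@@]1(C)O[Si](C)(C)C(C)(C)C | intermediate
11 | (2S,3R,4R)-4-[(benzyloxy)methyl]-3-[(2S)-butan-2-yl]-2-hydroxy-2,4-dimethylcyclohexan-1-one | CC[C@H](C)[C@@H]1[C@](C)(COCc2ccccc2)CCC(=O)[C@@]1(C)O | intermediate
12 | (4R,5R,6S)-4-[(benzyloxy)methyl]-5-[(2S)-butan-2-yl]-2,6-dihydroxy-4,6-dimethylcyclohex-2-en-1-one | CC[C@H](C)[C@@H]1[C@](C)(COCc2ccccc2)C=C(O)C(=O)[C@@]1(C)O | intermediate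
13 | (E)-pent-3-en-2-one | C/C=C/C(C)=O | starting material
14 | (4S,5R,6S)-4-[(benzyloxy)methyl]-5-[(2S)-butan-2-yl]-2,6-dihydroxy-4,6-dimethyl-3-[(2R)-4-oxopentan-2-yl]cyclohex-2-en-1-one | CC[C@H](C)[C@@H]1[C@](C)(COCc2ccccc2)C(=C(O)C(=O)[C@@]1(C)O)[C@H](C)CC(C)=O | intermediate
15 | (2S,3R,4S,4aR,5R,8aR)-4-[(benzyloxy)methyl]-3-[(2S)-butan-2-yl]-2,8a-dihydroxy-2,4,5-trimethylhexahydronaphthalene-1,7(2H,8H)-dione | CC[C@H](C)[C@@H]1[C@](C)(COCc3ccccc3)[C@H]2[C@H](C)CC(=O)C[C@]2(O)C(=O)[C@@]1(C)O | intermediate
16 | (2S,3R,4S,4aR,5R,7R,8aR)-4-[(benzyloxy)methyl]-3-[(2S)-butan-2-yl]-2,7,8a-trihydroxy-2,4,5,7-tetramethyloctahydronaphthalen-1(2H)-one | CC[C@H](C)[C@@H]1[C@](C)(COCc3ccccc3)[C@H]2[C@H](C)C[C@@](C)(O)C[C@]2(O)C(=O)[C@@]1(C)O | intermediate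
17 | (2S,3R,4S,4aR,5R,7R,8aR)-3-[(2S)-butan-2-yl]-2,7,8a-trihydroxy-4-(hydroxymethyl)-2,4,5,7-tetramethyloctahydronaphthalen-1(2H)-one | CC[C@H](C)[C@@H]1[C@](C)(CO)[C@H]2[C@H](C)C[C@@](C)(O)C[C@]2(O)C(=O)[C@@]1(C)O | intermediate
18 | (2S,3R,4S,4aR,5R,7R,8aR)-3-[(2S)-butan-2-yl]-4-formyl-2,7,8a-trihydroxy-2,4,5,7-tetramethyloctahydronaphthalen-1(2H)-one | CC[C@H](C)[C@@H]1[C@](C)(C=O)[C@H]2[C@H](C)C[C@@](C)(O)C[C@]2(O)C(=O)[C@@]1(C)O | intermediate
19 | (2S,3R,4S,4aR,5R,7R,8aR)-3-[(2S)-butan-2-yl]-2,7,8a-trihydroxy-4-(1-hydroxyprop-2-yn-1-yl)-2,4,5,7-tetramethyloctahydronaphthalen-1(2H)-one (both carbinol epimers) | CC[C@H](C)[C@@H]1[C@](C)(C(O)C#C)[C@H]2[C@H](C)C[C@@](C)(O)C[C@]2(O)C(=O)[C@@]1(C)O | intermediate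
20 | (2S,3R,4S,4aR,5R,7R,8aR)-3-[(2S)-butan-2-yl]-2,7,8a-trihydroxy-2,4,5,7-tetramethyl-4-(prop-2-ynoyl)octahydronaphthalen-1(2H)-one | CC[C@H](C)[C@@H]1[C@](C)(C(=O)C#C)[C@H]2[C@H](C)C[C@@](C)(O)C[C@]2(O)C(=O)[C@@]1(C)O | intermediate
21 | (2S,3R,4S,4aR,5R,7R,8aR)-3-[(2S)-butan-2-yl]-2,7,8a-trihydroxy-4-[(2E)-3-methoxyprop-2-enoyl]-2,4,5,7-tetramethyloctahydronaphthalen-1(2H)-one | CC[C@H](C)[C@@H]1[C@](C)(C(=O)/C=C/OC)[C@H]2[C@H](C)C[C@@](C)(O)C[C@]2(O)C(=O)[C@@]1(C)O | target

Total step count: 14.
Longest linear sequence: 14 steps, from (S)-2-methylbutan-1-ol (1) to 21; compounds 2, 6 and 13 enter as purchased reagents.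

Steps most likely to fail

1. Step 8. The intermolecular bond formation at the neopentyl donor carbon C-4a may be too slow. The aldol may fail to close because C-8a rests as its enol, or may close in the bridged sense onto C-1. The ketol may dehydrate, or the facial induction at C-5 may be mismatched. The fallback sets out from 12 and returns at 15. Conjugate addition of 12 to the smaller, more electrophilic pent-3-yn-2-one (DABCO cat., MeCN) should give the vinylogous Michael adduct F1. Pyrrolidine/AcOH-mediated aldol closure onto C-8a should then give the ring-B enone F2, which carries a C-5=C-6 double bond. Hydrogenation with [Ir(cod)(PCy3)(py)]PF6 and H2, directed to the β-face by the C-8a hydroxyl, would set C-5 by reagent delivery instead of by the Michael step.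

2. Step 3. The α-methyl enal may show insufficient endo preference, the catalyst may discriminate poorly between the diene faces against the sec-butyl centre, or the substituted diene terminus may react too slowly. The fallback sets out from 5 and returns at 8. The same cycloaddition with unhindered methyl acrylate, catalysed by whichever antipode of the oxazaborolidinium ion delivers the drawn C-3 configuration with this dienophile, should give the ester F3, whose C-4 configuration is irrelevant. LDA then MeI should methylate the ester enolate on the face opposite the neighbouring sec-butyl group, creating the quaternary centre by alkylation in the methylated ester F4. LiAlH4 reduction then gives 8.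

3. Step 9. The basic reagent may open the β-hydroxy ketone by retro-aldol cleavage, or axial attack may give the C-7 epimer. The fallback sets out from 15 and returns at 16. Non-basic methylenation (CH2Br2, Zn, TiCl4) should give the exocyclic alkene F5. Epoxidation with VO(acac)2 and tBuOOH, directed by the axial C-8a hydroxyl, should give the spiro-epoxide F6 with its oxygen on the β-face. LiEt3BH at −78 °C would open it at the CH2 terminus to give 16.

Further compounds
F1 | step 8 | (4S,5R,6S)-4-[(benzyloxy)methyl]-5-[(2S)-butan-2-yl]-2,6-dihydroxy-4,6-dimethyl-3-[(2Z)-4-oxopent-2-en-2-yl]cyclohex-2-en-1-one | CC[C@H](C)[C@@H]1[C@](C)(COCc2ccccc2)C(=C(O)C(=O)[C@@]1(C)O)/C(C)=C\C(C)=O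
F2 | step 8 | ring-B enone, the 5,6-didehydro analogue of 15 (configuration otherwise as in 15) | CC[C@H](C)[C@@H]1[C@](C)(COCc3ccccc3)[C@H]2C(C)=CC(=O)C[C@]2(O)C(=O)[C@@]1(C)O
F3 | step 3 | methyl (1R,2R)-2-[(2S)-butan-2-yl]-4-[(tert-butyldimethylsilyl)oxy]-3-methylcyclohex-3-ene-1-carboxylate | CC[C@H](C)[C@@H]1[C@H](C(=O)OC)CCC(O[Si](C)(C)C(C)(C)C)=C1C
F4 | step 3 | methyl (1R,2S)-2-[(2S)-butan-2-yl]-4-[(tert-butyldimethylsilyl)oxy]-1,3-dimethylcyclohex-3-ene-1-carboxylate | CC[C@H](C)[C@@H]1[C@](C)(C(=O)OC)CCC(O[Si](C)(C)C(C)(C)C)=C1C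
F5 | step 9 | 7-methylidene analogue of 15 (C-7 C=CH2 in place of C=O, configuration otherwise as in 15) | CC[C@H](C)[C@@H]1[C@](C)(COCc3ccccc3)[C@H]2[C@H](C)CC(=C)C[C@]2(O)C(=O)[C@@]1(C)O
F6 | step 9 | C-7 spiro-epoxide of F5 with the epoxide oxygen cis to the C-8a hydroxyl | CC[C@H](C)[C@@H]1[C@](C)(COCc4ccccc4)[C@H]2[C@H](C)C[C@@]3(OC3)C[C@]2(O)C(=O)[C@@]1(C)O
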